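The decision is where to put the next charge in the new flask, more coupling partner or more free catalyst, judged by the rate of making target at 50% conversion.

common to all: free catalyst 5.6 mol%

| flask | starting material | coupling partner | remark |
|---|---|---|---|
| Saturday's | 0.25 M | 4 equiv | run made earlier |
| Monday's | 0.50 M | 2 equiv | run made earlier |
| flask | 0.50 M | 4.00 equiv |  |

| run | time / min | target / % | starting material / % |
|---|---|---|---|
| Saturday's | 3.00 | 1.7 | 97.7 |
| Saturday's | 6.00 | 4.4 | 96.0 |
| Saturday's | 10.0 | 6.7 | 93.2 |
| Saturday's | 12.0 | 7.1 | 92.1 |
| Saturday's | 15.0 | 11.4 | 91.6 |
| Saturday's | 20.0 | 11.4 | 89.4 |
| Monday's | 1.50 | 1.8 | 97.3 |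
| Monday's | 5.00 | 6.6 | 94.1 |
| Monday's | 8.00 | 10.1 | 91.0 |
| Monday's | 12.0 | 13.2 | 87.5 |
| Monday's | 20.0 | 19.0 | 81.8 |

(readings scatter by 0.5 percentage points)

- no earlier run changes the charge of coupling partner; that part of a forecast is a guess

1. apparent order in coupling partner when 50% of the starting material are converted (percent change of the rate of making target for one percent more coupling partner charged)
2. factor on the rate of making target when 50% of the starting material are converted if free catalyst is charged twice over

Saturday's and Monday's runs both hold 1.00 M of coupling partner, and Monday's holds twice the molar free catalyst. On a clock scaled by catalyst the two runs overlay (variable time normalisation): Monday's shows 6.6% target at 5.00 min, Saturday's 6.7% at 10.0 min. The reckoning here takes that overlay as the zero of the scale, assumes turnover first order in starting material and in free catalyst, and reads the overlay as a catalyst loss going with the square of free catalyst, so that at a fixed concentration of coupling partner the share of free catalyst left depends on conversion and not on its charge.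

The quantity to carry is the catalyst's reach: the value of ln(starting material charged over starting material left) across which free catalyst falls by a factor of e. In Monday's run the first-order rate of using starting material drops from 0.0122 min⁻¹ to 0.00842 min⁻¹, which reads as a reach of 0.372.

The new flask differs from Monday's by its coupling partner, 2.00 M against 1.00 M. Taking turnover as first order in partner and the loss as indifferent to it, which is a guess, the flask buys more conversion per catalyst lost, with a reach of 0.744. At 50% conversion 39.4% of the free catalyst charged then stands, and with coupling partner held at its charge this reckoning gives an order in partner of 1.93 and a catalyst factor of 2.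

The forecast gives an order of 0.8 and a factor of 1.9, stating “Partner order is a guess”, and it stands lower on the order than this reckoning.

The flask gives an order of 2.5 and a factor of 2.41.

    2 free catalyst → spent catalyst A (k = 0.734 M⁻¹ min⁻¹)
    coupling partner + free catalyst → spent catalyst B (k = 0.00367 M⁻¹ min⁻¹)
    starting material + coupling partner + free catalyst → free catalyst + target (k = 0.539 M⁻² min⁻¹)

At 50% conversion, reached after 50.9 min, 57.5% of the catalyst stands as spent catalyst A, with spent catalyst B beside it, while the reach reckoned for this flask puts the catalyst lost by then at 60.6%. Saturday's run holds the same concentration of coupling partner, so it is given the reach of 0.372 read from Monday's run, and it is taken to start at half Monday's first-order starting rate of 0.0132 min⁻¹; conversion growing as reach times ln(1 + rate × time / reach) then leaves 89.3% starting material at 20.0 min, where Saturday's reading is 89.4%.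

The readings come from a simulation for an exercise; the scatter is artificial.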